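The route rests on cutting both ring bonds at the carbinol carbon of the 4-hydroxycyclohexanone ring, C1–C2 and C1–C6. C1 lies on the mirror plane that also contains the C4 carbonyl, carries two identical ring arms and has the oxidation level of an ester carbon. A five-carbon bis-Grignard reagent, whose central carbon (the future C4) is masked as a 5,5-dimethyl-1,3-dioxane, therefore adds twice to ethyl 3-(tert-butyldimethylsilyloxy)propanoate and delivers the carbocycle, both C–C bonds and the tertiary hydroxyl in one operation. The reagent is made in the flask from 2,2-bis(2-bromoethyl)-5,5-dimethyl-1,3-dioxane. Aqueous acid then frees ketone and primary alcohol together, and palmitoylation of the primary hydroxyl finishes.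

Key step: step 5

Remark: ring atoms are numbered C1 (carbinol carbon) to C4 (carbonyl carbon); the target has no stereocentre, because C1 carries two identical ring arms, so no SMILES string needs a stereodescriptor.

Step 1
Reactants: 1 diethyl 3-oxopentanedioate (diethyl acetonedicarboxylate)
Product: 2 ketal diester diethyl 2,2'-(5,5-dimethyl-1,3-dioxane-2,2-diyl)diacetate
Conditions: neopentyl glycol (1.5 equiv), TsOH·H2O (cat.), toluene, reflux, Dean–Stark
Reagents that add atoms: neopentyl glycol (2,2-dimethylpropane-1,3-diol), OCC(C)(C)CO
Why: Acid-catalysed ketalisation is driven forward by azeotropic removal of water, the six-membered dioxane being favoured by its gem-dimethyl group while the hindered neopentyl hydroxyls transesterify the ethyl esters only slowly.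

Step 2
Reactants: 2 ketal diester diethyl 2,2'-(5,5-dimethyl-1,3-dioxane-2,2-diyl)diacetate
Product: 3 diol 2,2'-(5,5-dimethyl-1,3-dioxane-2,2-diyl)di(ethan-1-ol)
Conditions: LiAlH4 (1.5 equiv), THF, 0 °C → rt; H2O, 15% aq. NaOH, H2O
Reagents that add atoms: none
Why: LiAlH4 ester reduction takes both ethoxycarbonyl groups to primary alcohols, and the ketal is inert to hydride and to the basic, non-extractive work-up that suits the water-soluble diol.

Step 3
Reactants: 3 diol 2,2'-(5,5-dimethyl-1,3-dioxane-2,2-diyl)di(ethan-1-ol)
Product: 4 dibromide 2,2-bis(2-bromoethyl)-5,5-dimethyl-1,3-dioxane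
Conditions: CBr4 (2.5 equiv), PPh3 (2.5 equiv), CH2Cl2, 0 °C → rt
Reagents that add atoms: carbon tetrabromide, BrC(Br)(Br)Br
Why: In the Appel reaction each primary hydroxyl becomes an alkoxyphosphonium ion that bromide displaces by SN2 under neutral conditions, which the acid-sensitive ketal tolerates.

Step 4
Reactants: 5 ethyl 3-hydroxypropanoate
Product: 6 silyl ether ester ethyl 3-[(tert-butyldimethylsilyl)oxy]propanoate
Conditions: TBSCl (1.1 equiv), imidazole (1.5 equiv), CH2Cl2, 0 °C → rt
Reagents that add atoms: tert-butyldimethylsilyl chloride (TBSCl), CC(C)(C)[Si](C)(C)Cl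
Why: Imidazole-mediated silylation of the unhindered primary alcohol gives a silyl ether that is stable to organomagnesium reagents and is later cleaved by the same aqueous acid that opens the ketal.

Step 5
Reactants: 4 dibromide 2,2-bis(2-bromoethyl)-5,5-dimethyl-1,3-dioxane; 6 silyl ether ester ethyl 3-[(tert-butyldimethylsilyl)oxy]propanoate
Product: 10 spiroketal carbinol 9-{2-[(tert-butyldimethylsilyl)oxy]ethyl}-3,3-dimethyl-1,5-dioxaspiro[5.5]undecan-9-ol, via bis-Grignard reagent 7 (not isolated), via keto-Grignard 8 (not isolated), via bromomagnesium alkoxide 9 (not isolated)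
Conditions: 4 (1.3 equiv), Mg turnings (activated with a crystal of iodine), THF (0.25 M), 25–30 °C; then 6 (1.0 equiv) in THF added slowly at −10 °C, → rt; sat. aq. NH4Cl
Reagents that add atoms: none
Why: Magnesium inserts into both primary C–Br bonds of 4 to give bis-Grignard reagent 7; one C–Mg terminus adds to the ester carbonyl of 6, and the tetrahedral alkoxide expels ethoxide to give ketone 8, which still carries the second C–Mg bond five atoms from the carbonyl carbon. That terminus then attacks the ketone in a 6-exo-trig closure, which forms the second ring bond and alkoxide 9, protonated to 10 on work-up. The closest known reaction type is the annulating double addition of pentane-1,5-diylbis(magnesium bromide) to esters, which gives 1-substituted cyclohexanols, taken together with the known Grignard reagents of 2-(2-bromoethyl)-5,5-dimethyl-1,3-dioxanes. No stereocentre is formed, because the new carbinol carbon carries two identical ring arms and 10 is achiral. The step needs ring closure to win over intermolecular addition, over enolisation of 8 with loss of silyloxide, and over Wurtz coupling or cyclopropane-forming 1,3-elimination within 7. The high effective molarity of the six-membered closure, slow addition of 6 to a slight excess of dilute 7 below 0 °C, and the six-membered ketal, which resists 1,3-elimination at or below 30 °C, secure this.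

Step 6
Reactants: 10 spiroketal carbinol 9-{2-[(tert-butyldimethylsilyl)oxy]ethyl}-3,3-dimethyl-1,5-dioxaspiro[5.5]undecan-9-ol
Product: 11 keto diol 4-hydroxy-4-(2-hydroxyethyl)cyclohexan-1-one
Conditions: 1 M aq. HCl/THF (1:3), rt; solid NaHCO3, concentrate, extract residue with EtOAc
Reagents that add atoms: water, O
Why: Acid-catalysed silyl ether solvolysis and ketal hydrolysis remove both protecting groups in one flask, in either order, while the tertiary alcohol, which is gamma to the new carbonyl and so has no retro-aldol or conjugate-elimination pathway, should survive dilute acid at room temperature.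

Step 7
Reactants: 11 keto diol 4-hydroxy-4-(2-hydroxyethyl)cyclohexan-1-one; 12 palmitoyl chloride (hexadecanoyl chloride)
Product: 13 target 2-(1-hydroxy-4-oxocyclohexyl)ethyl hexadecanoate
Conditions: 12 (1.05 equiv, slow addition), pyridine, CH2Cl2, −10 → 0 °C
Reagents that add atoms: none
Why: Pyridine-mediated O-acylation (nucleophilic acyl substitution) with one equivalent of acid chloride at low temperature should occur only at the primary hydroxyl, since the tertiary alcohol is too hindered and the ketone is inert.

Compound list
1 | diethyl 3-oxopentanedioate (diethyl acetonedicarboxylate) | CCOC(=O)CC(=O)CC(=O)OCC | starting material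
2 | diethyl 2,2'-(5,5-dimethyl-1,3-dioxane-2,2-diyl)diacetate | CCOC(=O)CC1(CC(=O)OCC)OCC(C)(C)CO1 | intermediate
3 | 2,2'-(5,5-dimethyl-1,3-dioxane-2,2-diyl)di(ethan-1-ol) | OCCC1(CCO)OCC(C)(C)CO1 | intermediate
4 | 2,2-bis(2-bromoethyl)-5,5-dimethyl-1,3-dioxane | BrCCC1(CCBr)OCC(C)(C)CO1 | intermediate
5 | ethyl 3-hydroxypropanoate | CCOC(=O)CCO | starting material
6 | ethyl 3-[(tert-butyldimethylsilyl)oxy]propanoate | CCOC(=O)CCO[Si](C)(C)C(C)(C)C | intermediate
7 | [(5,5-dimethyl-1,3-dioxane-2,2-diyl)di(ethane-2,1-diyl)]bis(bromomagnesium), the bis-Grignard reagent of 4 | Br[Mg]CCC1(CC[Mg]Br)OCC(C)(C)CO1 | intermediate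
8 | 5-{2-[2-(bromomagnesio)ethyl]-5,5-dimethyl-1,3-dioxan-2-yl}-1-[(tert-butyldimethylsilyl)oxy]pentan-3-one | CC(C)(C)[Si](C)(C)OCCC(=O)CCC1(CC[Mg]Br)OCC(C)(C)CO1 | intermediate
9 | bromomagnesium 9-{2-[(tert-butyldimethylsilyl)oxy]ethyl}-3,3-dimethyl-1,5-dioxaspiro[5.5]undecan-9-olate | CC(C)(C)[Si](C)(C)OCCC1(O[Mg]Br)CCC2(CC1)OCC(C)(C)CO2 | intermediate
10 | 9-{2-[(tert-butyldimethylsilyl)oxy]ethyl}-3,3-dimethyl-1,5-dioxaspiro[5.5]undecan-9-ol | CC(C)(C)[Si](C)(C)OCCC1(O)CCC2(CC1)OCC(C)(C)CO2 | intermediate
11 | 4-hydroxy-4-(2-hydroxyethyl)cyclohexan-1-one | OCCC1(O)CCC(=O)CC1 | intermediate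
12 | palmitoyl chloride (hexadecanoyl chloride) | CCCCCCCCCCCCCCCC(=O)Cl | starting material
13 | 2-(1-hydroxy-4-oxocyclohexyl)ethyl hexadecanoate | CCCCCCCCCCCCCCCC(=O)OCCC1(O)CCC(=O)CC1 | target

Total step count: 7. Longest linear sequence: 6 steps (steps 1, 2, 3, 5, 6, 7); step 4 is a one-step side branch.

Steps most likely to fail

Step 5. The bis-organomagnesium reagent may form incompletely or couple with itself. The first adduct may also react intermolecularly and oligomerise, or the intermediate ketone may be enolised and lose silyloxide before the ring closes. The fallback gives up the double addition. It sets out from dibromide 4 and rejoins the route at keto diol 11. 1,3-Dithiane is lithiated (n-BuLi, THF, −30 °C) and alkylated with 4, and a second equivalent of n-BuLi closes the ring by intramolecular alkylation (Corey–Seebach bis-alkylation). This should give 3,3-dimethyl-1,5-dioxa-10,14-dithiadispiro[5.2.5.2]hexadecane F1. Oxidative dethioketalisation with [bis(trifluoroacetoxy)iodo]benzene in NaHCO3-buffered aqueous MeCN should give 3,3-dimethyl-1,5-dioxaspiro[5.5]undecan-9-one F2. Aldol addition of the lithium enolate of ethyl acetate (LiN(i-Pr)2, THF, −78 °C) should give ethyl 2-(9-hydroxy-3,3-dimethyl-1,5-dioxaspiro[5.5]undecan-9-yl)acetate F3. LiAlH4 in THF should give 9-(2-hydroxyethyl)-3,3-dimethyl-1,5-dioxaspiro[5.5]undecan-9-ol F4, and the aqueous acid of step 6 should convert F4 into 11.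

Step 1. The strongly enolised keto diester may ketalise only to a stalled equilibrium, and the diol may transesterify the ethyl esters during the long heating. The fallback sets out from 1 and returns at 2 by a water-free two-stage exchange. Treatment of 1 with triethyl orthoformate and catalytic H2SO4 in ethanol should give the enol ether diethyl (E)-3-ethoxypent-2-enedioate F6; the E isomer is expected to predominate, and the geometry is lost in the next operation. Heating F6 with neopentyl glycol and pyridinium p-toluenesulfonate in toluene while ethanol distils off should give 2 by acetal exchange at the protonated enol ether carbon.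

Step 6. The robust dioxane may need long acid exposure, during which the tertiary alcohol could dehydrate, and the small water-soluble keto diol may be lost on isolation. The fallback sets out from 10 and returns at target 13, at the cost of one extra step, by acylating before the ketone is unmasked so that every intermediate is lipophilic. Bu4NF in THF should cleave only the silyl ether and give 9-(2-hydroxyethyl)-3,3-dimethyl-1,5-dioxaspiro[5.5]undecan-9-ol F4, the diol already named in the first fallback. Palmitoyl chloride 12 with pyridine in CH2Cl2 at 0 °C should acylate its primary hydroxyl and give 2-(9-hydroxy-3,3-dimethyl-1,5-dioxaspiro[5.5]undecan-9-yl)ethyl hexadecanoate F5. Pyridinium p-toluenesulfonate in acetone/H2O (10:1) at 50 °C should then open the ketal and give 13.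

Further compounds
F1 | step 5 | 3,3-dimethyl-1,5-dioxa-10,14-dithiadispiro[5.2.5.2]hexadecane | CC1(C)COC2(CCC3(CC2)SCCCS3)OC1
F2 | step 5 | 3,3-dimethyl-1,5-dioxaspiro[5.5]undecan-9-one | CC1(C)COC2(CCC(=O)CC2)OC1
F3 | step 5 | ethyl 2-(9-hydroxy-3,3-dimethyl-1,5-dioxaspiro[5.5]undecan-9-yl)acetate | CCOC(=O)CC1(O)CCC2(CC1)OCC(C)(C)CO2
F4 | step 5 | 9-(2-hydroxyethyl)-3,3-dimethyl-1,5-dioxaspiro[5.5]undecan-9-ol | OCCC1(O)CCC2(CC1)OCC(C)(C)CO2
F5 | step 6 | 2-(9-hydroxy-3,3-dimethyl-1,5-dioxaspiro[5.5]undecan-9-yl)ethyl hexadecanoate | CCCCCCCCCCCCCCCC(=O)OCCC1(O)CCC2(CC1)OCC(C)(C)CO2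
F6 | step 1 | diethyl (E)-3-ethoxypent-2-enedioate | CCOC(=O)/C=C(/OCC)CC(=O)OCC
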